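The cyclohexane ring is disconnected at C5–C10 (the bond joining the isopropenyl-bearing CH to the quaternary methyl carbon) and at C6–C7 (the lactone ring-fusion bond). One thermal operation on an acyclic allyl vinyl ether makes both bonds. A chair Claisen rearrangement forms C5–C10, sets C5 and quaternary C10, and releases a β,γ-unsaturated aldehyde. That aldehyde closes the ring at once by an isopulegol-type carbonyl-ene reaction (C6–C7), setting C6, C7 and the exocyclic methylene. The step exploits the all-equatorial cyclohexane with adjacent isopropenyl and quaternary carbons and the trans C6–O/C7–C relationship. The precursor is a D-tartrate-derived (E)-enol ether of (E)-4-hydroxy-3-methylbut-2-enal carrying a (Z)-allylic silyl ether.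

Key step: step 13

Atom labels used below (target skeleton): ring carbons C5 (isopropenyl), C6 (lactone O), C7 (attached to lactone α-carbon), C8 (O-angeloyl), C9 (OAc), C10 (quaternary; methyl = C14; vinyl = C1=C2); lactone C11 (α-carbon), C12 (C=O), C13 (=CH2); isopropenyl C4(=C3H2)C15H3.
Remark: compound 1 (acetonide of dimethyl D-tartrate) and compound 10 (sold as an aqueous solution) are taken as commercial.

Step 1
Reactants: 1 dimethyl (4S,5S)-2,2-dimethyl-1,3-dioxolane-4,5-dicarboxylate
Product: 2 methyl (4S,5R)-5-(hydroxymethyl)-2,2-dimethyl-1,3-dioxolane-4-carboxylate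
Conditions: NaBH4 (0.6 equiv), MeOH, 0 °C; unreacted 1 recovered
Reagents that add atoms: none
Why: Partial borohydride reduction of an α-alkoxy ester; 1 is C2-symmetric, so either ester gives the same hydroxy ester, and the two stereocentres (later C8 and C9) come unchanged from D-tartaric acid.

Step 2
Reactants: 2 methyl (4S,5R)-5-(hydroxymethyl)-2,2-dimethyl-1,3-dioxolane-4-carboxylate
Product: 3 methyl (4S,5S)-5-formyl-2,2-dimethyl-1,3-dioxolane-4-carboxylate
Conditions: Dess–Martin periodinane, NaHCO3, CH2Cl2, 0 °C to rt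
Reagents that add atoms: none
Why: Dess–Martin oxidation under buffered conditions should give the α-alkoxy aldehyde without epimerisation.

Step 3
Reactants: 3 methyl (4S,5S)-5-formyl-2,2-dimethyl-1,3-dioxolane-4-carboxylate
Product: 4 methyl (4S,5R)-5-ethynyl-2,2-dimethyl-1,3-dioxolane-4-carboxylate
Conditions: dimethyl (1-diazo-2-oxopropyl)phosphonate, K2CO3, MeOH, 0 °C to rt
Reagents that add atoms: dimethyl (1-diazo-2-oxopropyl)phosphonate, CC(=O)C(=[N+]=[N-])P(=O)(OC)OC
Why: Ohira–Bestmann (Seyferth–Gilbert) homologation turns the aldehyde into the terminal alkyne (C10≡C1); the trans-dioxolane is the thermodynamic isomer, so base cannot erode it, and the methyl ester is inert in methanol.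

Step 4
Reactants: 4 methyl (4S,5R)-5-ethynyl-2,2-dimethyl-1,3-dioxolane-4-carboxylate
Product: 5 (4S,5R)-5-ethynyl-2,2-dimethyl-1,3-dioxolane-4-carbaldehyde
Conditions: i-Bu2AlH (1.1 equiv), CH2Cl2, −78 °C; aqueous potassium sodium tartrate (KNaC4H4O6) work-up; crude aldehyde used directly
Reagents that add atoms: none
Why: Half-reduction of an α-alkoxy ester stops at the aldehyde because the tetrahedral aluminium hemiacetal survives at −78 °C until work-up.

Step 5
Reactants: 5 (4S,5R)-5-ethynyl-2,2-dimethyl-1,3-dioxolane-4-carbaldehyde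
Product: 6 ethyl (2Z)-3-[(4R,5R)-5-ethynyl-2,2-dimethyl-1,3-dioxolan-4-yl]-2-methylprop-2-enoate
Conditions: (CF3CH2O)2P(O)CH(CH3)CO2Et, KN(SiMe3)2, 18-crown-6, THF, −78 °C
Reagents that add atoms: ethyl 2-[bis(2,2,2-trifluoroethoxy)phosphoryl]propanoate, CCOC(=O)C(C)P(=O)(OCC(F)(F)F)OCC(F)(F)F
Why: The Still–Gennari variant of the Horner–Wadsworth–Emmons olefination should give the (Z)-trisubstituted enoate (C7=C11) under kinetic control, α-alkoxy aldehydes being favourable substrates.

Step 6
Reactants: 6 ethyl (2Z)-3-[(4R,5R)-5-ethynyl-2,2-dimethyl-1,3-dioxolan-4-yl]-2-methylprop-2-enoate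
Product: 7 (2Z)-3-[(4R,5R)-5-ethynyl-2,2-dimethyl-1,3-dioxolan-4-yl]-2-methylprop-2-en-1-ol
Conditions: i-Bu2AlH (2.5 equiv), CH2Cl2, −78 °C
Reagents that add atoms: none
Why: 1,2-Reduction of the enoate to the allylic alcohol (C12) keeps the (Z) geometry.

Step 7
Reactants: 7 (2Z)-3-[(4R,5R)-5-ethynyl-2,2-dimethyl-1,3-dioxolan-4-yl]-2-methylprop-2-en-1-ol
Product: 8 tert-butyl{[(2Z)-3-[(4R,5R)-5-ethynyl-2,2-dimethyl-1,3-dioxolan-4-yl]-2-methylprop-2-en-1-yl]oxy}dimethylsilane
Conditions: TBSCl, imidazole, DMF, rt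
Reagents that add atoms: tert-butyldimethylsilyl chloride, CC(C)(C)[Si](C)(C)Cl
Why: Standard silylation of a primary allylic alcohol; the ether must survive the copper steps and 180 °C.

Step 8
Reactants: 8 tert-butyl{[(2Z)-3-[(4R,5R)-5-ethynyl-2,2-dimethyl-1,3-dioxolan-4-yl]-2-methylprop-2-en-1-yl]oxy}dimethylsilane
Product: 9 2-[(1E)-2-{(4R,5R)-5-[(1Z)-3-{[tert-butyl(dimethyl)silyl]oxy}-2-methylprop-1-en-1-yl]-2,2-dimethyl-1,3-dioxolan-4-yl}prop-1-en-1-yl]-4,4,5,5-tetramethyl-1,3,2-dioxaborolane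
Conditions: B2pin2, CH3I, CuCl (cat.), Xantphos (cat.), NaOt-Bu, THF, rt
Reagents that add atoms: bis(pinacolato)diboron, CC1(C)OB(OC1(C)C)B1OC(C)(C)C(C)(C)O1; iodomethane, CI
Why: Copper-catalysed methylboration: syn borylcupration puts boron on the terminal carbon (C1) and copper on C10, and methylation of the alkenylcopper with retention gives the (E)-alkenyl boronate with C9 trans to boron.

Step 9
Reactants: 10 2,2-dimethoxyacetaldehyde
Product: 11 ethyl (2E)-4,4-dimethoxy-2-methylbut-2-enoate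
Conditions: Ph3P=C(CH3)CO2Et, CH2Cl2, rt
Reagents that add atoms: ethyl 2-(triphenylphosphoranylidene)propanoate, CCOC(=O)C(C)=P(c1ccccc1)(c1ccccc1)c1ccccc1
Why: Wittig olefination with a stabilised ylide should give the (E)-enoate (C4=C5).

Step 10
Reactants: 11 ethyl (2E)-4,4-dimethoxy-2-methylbut-2-enoate
Product: 12 (2E)-4,4-dimethoxy-2-methylbut-2-en-1-ol
Conditions: i-Bu2AlH (2.5 equiv), CH2Cl2, −78 °C
Reagents that add atoms: none
Why: 1,2-Reduction of the enoate; the acetal is inert to the hydride.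

Step 11
Reactants: 12 (2E)-4,4-dimethoxy-2-methylbut-2-en-1-ol
Product: 13 (2E)-4-hydroxy-3-methylbut-2-enal
Conditions: Amberlyst-15, acetone/H2O, rt; used freshly
Reagents that add atoms: water, O
Why: Mild acid hydrolysis of an allylic dimethyl acetal; the (E) hydroxy enal cannot close to a lactol and is used at once.

Step 12
Reactants: 9 the (E)-alkenyl pinacol boronate, 13 (2E)-4-hydroxy-3-methylbut-2-enal
Product: 14 (2E)-4-{[(1E)-2-{(4R,5R)-5-[(1Z)-3-{[tert-butyl(dimethyl)silyl]oxy}-2-methylprop-1-en-1-yl]-2,2-dimethyl-1,3-dioxolan-4-yl}prop-1-en-1-yl]oxy}-3-methylbut-2-enal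
Conditions: Cu(OAc)2 (2 equiv), Et3N (4 equiv), 13 in excess, 4 Å MS, CH2Cl2, rt, air; chromatography on Et3N-deactivated silica
Reagents that add atoms: none
Why: Chan–Lam-type copper-promoted C–O coupling of an alkenyl boronate with an allylic alcohol runs at room temperature with retention of alkene geometry and should tolerate the enal, giving the (E)-enol ether (C9 trans to O).

Step 13
Reactants: 14 the (E,E)-allyl vinyl ether
Product: 16 (3aR,4S,5S,6R,7S,7aR)-7-(3-{[tert-butyl(dimethyl)silyl]oxy}prop-1-en-2-yl)-6-hydroxy-2,2,4-trimethyl-5-(prop-1-en-2-yl)hexahydro-1,3-benzodioxole-4-carbaldehyde, via dialdehyde 15 (not isolated)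
Conditions: PhMe (0.01 M, degassed), BHT (cat.), sealed tube, 180 °C
Reagents that add atoms: none
Why: Heating triggers a Claisen [3,3] rearrangement of the (E,E)-allyl vinyl ether through a chair transition state with C9 and the formyl carbon C6 pseudo-equatorial, which forms C5–C10, creates C5 and the quaternary C10 and turns the unreactive conjugated enal into the β,γ-unsaturated aldehyde 15; its C6 carbonyl is then attacked by C7 of the (Z)-alkene in an intramolecular carbonyl-ene reaction that forms C6–C7 and moves the double bond to C11=C13. The closest known reaction type is the thermal domino Claisen/carbonyl-ene sequence, the second half being the citronellal-to-isopulegol cyclisation. Only the cyclohexane C5–C10 is closed, in a 6-exo-trig sense through a chair. C5 and C10 are fixed by the two (E) geometries and by attack on the enol ether face anti to C8 of the dioxolane, with the C9–O bond inside and H9 next to the C10 methyl; C6 and C7 are fixed by the chair ene transition state, in which an axial C6–O would meet the axial C10 methyl and allylic strain in the (Z)-alkene keeps the C7 substituent equatorial. The step needs chemoselectivity between the two aldehydes of 15 and hydrogen transfer from C13 instead of C12: the C1 aldehyde could reach C7 only by building a trans-fused bicyclo[3.3.0] ring across the acetonide, and the (Z) geometry puts the methyl group on the side of the vinylic hydrogen, where the carbonyl oxygen lies in the chair.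

Step 14
Reactants: 16 the cyclohexanol aldehyde
Product: 17 the 4-ethynyl analogue of 16 (C10–CHO replaced by C10–C≡CH; C6–OH, silyl ether, acetonide and all stereocentres as in 16)
Conditions: dimethyl (1-diazo-2-oxopropyl)phosphonate, K2CO3, MeOH, rt
Reagents that add atoms: dimethyl (1-diazo-2-oxopropyl)phosphonate, CC(=O)C(=[N+]=[N-])P(=O)(OC)OC
Why: Ohira–Bestmann homologation of a non-enolisable neopentyl aldehyde gives the C1≡C2 alkyne; it is done before the base-sensitive α-methylene lactone exists.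

Step 15
Reactants: 17 the silyl-protected alkyne
Product: 18 the diol (C6–OH and C12–OH free; alkyne and acetonide as in 17)
Conditions: HF·pyridine, pyridine, THF, 0 °C to rt
Reagents that add atoms: none
Why: Fluoride cleavage of the primary allylic silyl ether; the buffered medium should spare the acetonide.

Step 16
Reactants: 18 the diol
Product: 21 the acetonide-protected trans-fused α-methylene-γ-butyrolactone (O6–C12 lactone; C10 ethynyl and methyl; C5 isopropenyl), via hydroxy enal 19 (not isolated), via lactol 20 (not isolated)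
Conditions: TEMPO (cat.), PhI(OAc)2 (2.5 equiv), CH2Cl2, rt
Reagents that add atoms: none
Why: Oxoammonium-mediated oxidative lactonisation: the primary allylic alcohol is oxidised selectively, the enal is trapped by the C6 hydroxyl as a lactol and oxidised on to the lactone; O8 is held in the acetonide, so only the lactone to O6 can form.

Step 17
Reactants: 21 the acetonide lactone
Product: 22 the C8,C9-diol lactone
Conditions: AcOH/H2O (4:1), 45 °C
Reagents that add atoms: none
Why: Acid hydrolysis of the strained trans-fused acetonide; alkyne, isopropenyl and methylene lactone should tolerate dilute acetic acid.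

Step 18
Reactants: 22 the C8,C9-diol lactone
Product: 23 the C8 angelate (C9–OH free)
Conditions: (Z)-2-methylbut-2-enoic acid, 2,4,6-trichlorobenzoyl chloride, Et3N, PhMe, rt; then 22 (1.1 equiv of anhydride), 75 °C
Reagents that add atoms: angelic acid [(2Z)-2-methylbut-2-enoic acid], C/C=C(/C)C(=O)O
Why: Yamaguchi-type esterification through the mixed anhydride without a nucleophilic catalyst avoids angelate-to-tiglate isomerisation, and the C8 hydroxyl should react before the C9 hydroxyl, which is flanked by quaternary C10.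

Step 19
Reactants: 23 the C8 angelate
Product: 24 the C8 angelate C9 acetate (terminal alkyne)
Conditions: Ac2O, pyridine, DMAP (cat.), CH2Cl2, rt
Reagents that add atoms: acetic anhydride, CC(=O)OC(C)=O
Why: DMAP-catalysed acetylation of the remaining hindered secondary alcohol.

Step 20
Reactants: 24 the C8 angelate C9 acetate
Product: 25 target CNP0582479.1
Conditions: AcOH (1.5 equiv), [RuCl2(p-cymene)]2 (cat.), P(4-ClC6H4)3 (cat.), DMAP (cat.), PhMe, 60 °C
Reagents that add atoms: acetic acid, CC(=O)O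
Why: Ruthenium-catalysed anti-Markovnikov addition of a carboxylic acid to a terminal alkyne via a vinylidene complex; attack of acetate at the vinylidene carbon followed by protonation should give the (Z)-enol acetate.

Compound list
1 | dimethyl (4S,5S)-2,2-dimethyl-1,3-dioxolane-4,5-dicarboxylate | COC(=O)[C@H]1OC(C)(C)O[C@@H]1C(=O)OC | starting material
2 | methyl (4S,5R)-5-(hydroxymethyl)-2,2-dimethyl-1,3-dioxolane-4-carboxylate | COC(=O)[C@H]1OC(C)(C)O[C@@H]1CO | intermediate
3 | methyl (4S,5S)-5-formyl-2,2-dimethyl-1,3-dioxolane-4-carboxylate | COC(=O)[C@H]1OC(C)(C)O[C@@H]1C=O | intermediate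
4 | methyl (4S,5R)-5-ethynyl-2,2-dimethyl-1,3-dioxolane-4-carboxylate | COC(=O)[C@H]1OC(C)(C)O[C@@H]1C#C | intermediate
5 | (4S,5R)-5-ethynyl-2,2-dimethyl-1,3-dioxolane-4-carbaldehyde | O=C[C@H]1OC(C)(C)O[C@@H]1C#C | intermediate
6 | ethyl (2Z)-3-[(4R,5R)-5-ethynyl-2,2-dimethyl-1,3-dioxolan-4-yl]-2-methylprop-2-enoate | CCOC(=O)/C(C)=C\[C@H]1OC(C)(C)O[C@@H]1C#C | intermediate
7 | (2Z)-3-[(4R,5R)-5-ethynyl-2,2-dimethyl-1,3-dioxolan-4-yl]-2-methylprop-2-en-1-ol | OC/C(C)=C\[C@H]1OC(C)(C)O[C@@H]1C#C | intermediate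
8 | tert-butyl{[(2Z)-3-[(4R,5R)-5-ethynyl-2,2-dimethyl-1,3-dioxolan-4-yl]-2-methylprop-2-en-1-yl]oxy}dimethylsilane | CC(C)(C)[Si](C)(C)OC/C(C)=C\[C@H]1OC(C)(C)O[C@@H]1C#C | intermediate
9 | 2-[(1E)-2-{(4R,5R)-5-[(1Z)-3-{[tert-butyl(dimethyl)silyl]oxy}-2-methylprop-1-en-1-yl]-2,2-dimethyl-1,3-dioxolan-4-yl}prop-1-en-1-yl]-4,4,5,5-tetramethyl-1,3,2-dioxaborolane | CC(C)(C)[Si](C)(C)OC/C(C)=C\[C@H]1OC(C)(C)O[C@@H]1/C(C)=C/B1OC(C)(C)C(C)(C)O1 | intermediate
10 | 2,2-dimethoxyacetaldehyde | COC(OC)C=O | starting material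
11 | ethyl (2E)-4,4-dimethoxy-2-methylbut-2-enoate | CCOC(=O)/C(C)=C/C(OC)OC | intermediate
12 | (2E)-4,4-dimethoxy-2-methylbut-2-en-1-ol | OC/C(C)=C/C(OC)OC | intermediate
13 | (2E)-4-hydroxy-3-methylbut-2-enal | OC/C(C)=C/C=O | intermediate
14 | (2E)-4-{[(1E)-2-{(4R,5R)-5-[(1Z)-3-{[tert-butyl(dimethyl)silyl]oxy}-2-methylprop-1-en-1-yl]-2,2-dimethyl-1,3-dioxolan-4-yl}prop-1-en-1-yl]oxy}-3-methylbut-2-enal | CC(C)(C)[Si](C)(C)OC/C(C)=C\[C@H]1OC(C)(C)O[C@@H]1/C(C)=C/OC/C(C)=C/C=O | intermediate
15 | (2S,3S)-3-{(4R,5R)-5-[(1Z)-3-{[tert-butyl(dimethyl)silyl]oxy}-2-methylprop-1-en-1-yl]-2,2-dimethyl-1,3-dioxolan-4-yl}-3-methyl-2-(prop-1-en-2-yl)butanedial | O=C[C@@H](C(C)=C)[C@](C)(C=O)[C@H]1OC(C)(C)O[C@@H]1/C=C(/C)CO[Si](C)(C)C(C)(C)C | intermediate (not isolated)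
16 | (3aR,4S,5S,6R,7S,7aR)-7-(3-{[tert-butyl(dimethyl)silyl]oxy}prop-1-en-2-yl)-6-hydroxy-2,2,4-trimethyl-5-(prop-1-en-2-yl)hexahydro-1,3-benzodioxole-4-carbaldehyde | O=C[C@@]1(C)[C@H](C(C)=C)[C@@H](O)[C@H](C(=C)CO[Si](C)(C)C(C)(C)C)[C@H]2OC(C)(C)O[C@H]12 | intermediate
17 | 4-ethynyl analogue of 16 (CHO replaced by C≡CH; all else as in 16) | C#C[C@@]1(C)[C@H](C(C)=C)[C@@H](O)[C@H](C(=C)CO[Si](C)(C)C(C)(C)C)[C@H]2OC(C)(C)O[C@H]12 | intermediate
18 | desilylated 17: C6 secondary alcohol with C12 primary allylic alcohol | C#C[C@@]1(C)[C@H](C(C)=C)[C@@H](O)[C@H](C(=C)CO)[C@H]2OC(C)(C)O[C@H]12 | intermediate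
19 | hydroxy enal (C12 aldehyde, C6–OH free) | C#C[C@@]1(C)[C@H](C(C)=C)[C@@H](O)[C@H](C(=C)C=O)[C@H]2OC(C)(C)O[C@H]12 | intermediate (not isolated)
20 | lactol (O6–C12 hemiacetal, both anomers) | C#C[C@@]1(C)[C@H](C(C)=C)[C@H]3OC(O)C(=C)[C@@H]3[C@H]2OC(C)(C)O[C@H]12 | intermediate (not isolated)
21 | acetonide-protected trans-fused α-methylene-γ-butyrolactone with C10 ethynyl/methyl and C5 isopropenyl | C#C[C@@]1(C)[C@H](C(C)=C)[C@H]3OC(=O)C(=C)[C@@H]3[C@H]2OC(C)(C)O[C@H]12 | intermediate
22 | C8,C9-diol lactone (both hydroxyls equatorial, trans) | C#C[C@@]1(C)[C@H](C(C)=C)[C@H]2OC(=O)C(=C)[C@@H]2[C@@H](O)[C@@H]1O | intermediate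
23 | C8 O-angeloyl, C9 hydroxy lactone | C#C[C@@]1(C)[C@H](C(C)=C)[C@H]2OC(=O)C(=C)[C@@H]2[C@@H](OC(=O)/C(C)=C\C)[C@@H]1O | intermediate
24 | C8 O-angeloyl, C9 O-acetyl lactone with C10 ethynyl | C#C[C@@]1(C)[C@H](C(C)=C)[C@H]2OC(=O)C(=C)[C@@H]2[C@@H](OC(=O)/C(C)=C\C)[C@@H]1OC(C)=O | intermediate
25 | CNP0582479.1 | C=C1C(=O)O[C@H]2[C@H]1[C@@H](OC(=O)/C(C)=C\C)[C@H](OC(C)=O)[C@@](C)(/C=C\OC(C)=O)[C@@H]2C(=C)C | target

Total step count: 20. Longest linear sequence: 17 (steps 1–8 and 12–20).

Steps most likely to fail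

Step 13. The risk is erosion of facial selectivity in the sigmatropic step at 180 °C, and isomerisation of the transient β,γ-unsaturated aldehyde into conjugation before the ene closure. The fallback sets out from 9 and the acetal alcohol 12. The same copper-promoted coupling would give the enol ether dimethyl acetal F1. Claisen rearrangement alone (PhMe, 140 °C) would give the α-quaternary aldehyde acetal F2, in which the second aldehyde stays masked. Mild acetal cleavage (LiBF4, wet MeCN) would release dialdehyde 15, which is treated at once with Me2AlCl (CH2Cl2, −78 °C) for a Lewis-acid-promoted carbonyl-ene closure, returning to the route at 16.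

Step 12. The risk is protodeboronation or acetate transfer to the hindered alkenyl boronate outrunning C–O coupling with the sensitive hydroxy enal. The fallback sets out from 9. Iododeboronation (NaI, TsN(Cl)Na, aqueous THF) would give the (E)-alkenyl iodide F3 with retention. Ullmann-type vinylation (CuI, 3,4,7,8-tetramethyl-1,10-phenanthroline, Cs2CO3, PhMe, 80 °C) of (2E)-4-hydroxy-3-methylbut-2-en-1-yl acetate F4 (from prenyl acetate by SeO2/t-BuOOH allylic oxidation) would give the enol ether acetate F5. Methanolysis (K2CO3, MeOH) to the allylic alcohol F6 and MnO2 oxidation would return to the route at 14.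

Step 18. The risk is poor discrimination between the C8 and C9 hydroxyls (bis-acylation or the C9 ester), or base-induced relactonisation toward O8 at 75 °C. The fallback sets out from 22. Silylation of the less hindered hydroxyl (Et3SiCl, imidazole, −20 °C) would give the C8 triethylsilyl ether F7. Acetylation of the C9 hydroxyl (Ac2O, DMAP, pyridine) would give the silyl ether acetate F8. Desilylation (HF·pyridine) would give the C9 acetate C8 alcohol F9, and angeloylation of its only free hydroxyl by the mixed-anhydride method would return to the route at 24.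

Further compounds
F1 | step 13 | (E)-enol ether dimethyl acetal: tert-butyl{[(2Z)-3-{(4R,5R)-5-[(1E)-1-{[(2E)-4,4-dimethoxy-2-methylbut-2-en-1-yl]oxy}prop-1-en-2-yl]-2,2-dimethyl-1,3-dioxolan-4-yl}-2-methylprop-2-en-1-yl]oxy}dimethylsilane | CC(C)(C)[Si](C)(C)OC/C(C)=C\[C@H]1OC(C)(C)O[C@@H]1/C(C)=C/OC/C(C)=C/C(OC)OC
F2 | step 13 | α-quaternary aldehyde acetal: (2S,3S)-2-{(4R,5R)-5-[(1Z)-3-{[tert-butyl(dimethyl)silyl]oxy}-2-methylprop-1-en-1-yl]-2,2-dimethyl-1,3-dioxolan-4-yl}-3-(dimethoxymethyl)-2,4-dimethylpent-4-enal | COC(OC)[C@@H](C(C)=C)[C@](C)(C=O)[C@H]1OC(C)(C)O[C@@H]1/C=C(/C)CO[Si](C)(C)C(C)(C)C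
F3 | step 12 | (E)-alkenyl iodide: tert-butyl{[(2Z)-3-{(4R,5R)-5-[(1E)-1-iodoprop-1-en-2-yl]-2,2-dimethyl-1,3-dioxolan-4-yl}-2-methylprop-2-en-1-yl]oxy}dimethylsilane | CC(C)(C)[Si](C)(C)OC/C(C)=C\[C@H]1OC(C)(C)O[C@@H]1/C(C)=C/I
F4 | step 12 | (2E)-4-hydroxy-3-methylbut-2-en-1-yl acetate | CC(=O)OC/C=C(\C)CO
F5 | step 12 | enol ether acetate (14 with CH2OAc in place of CHO) | CC(C)(C)[Si](C)(C)OC/C(C)=C\[C@H]1OC(C)(C)O[C@@H]1/C(C)=C/OC/C(C)=C/COC(C)=O
F6 | step 12 | allylic alcohol (14 with CH2OH in place of CHO) | CC(C)(C)[Si](C)(C)OC/C(C)=C\[C@H]1OC(C)(C)O[C@@H]1/C(C)=C/OC/C(C)=C/CO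
F7 | step 18 | C8 triethylsilyl ether of 22 | C#C[C@@]1(C)[C@H](C(C)=C)[C@H]2OC(=O)C(=C)[C@@H]2[C@@H](O[Si](CC)(CC)CC)[C@@H]1O
F8 | step 18 | C8 triethylsilyl ether C9 acetate | C#C[C@@]1(C)[C@H](C(C)=C)[C@H]2OC(=O)C(=C)[C@@H]2[C@@H](O[Si](CC)(CC)CC)[C@@H]1OC(C)=O
F9 | step 18 | C9 acetate C8 alcohol | C#C[C@@]1(C)[C@H](C(C)=C)[C@H]2OC(=O)C(=C)[C@@H]2[C@@H](O)[C@@H]1OC(C)=O
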